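**The question.** How much X stands in the flask at 12 h, and what has stopped it by then?

| flask | Q | E | remark | time |
|---|---|---|---|---|
| Wednesday's | 0.50 M | 0.50 M | run made earlier |  |
| Sunday's | 2 M | 0.50 M | run made earlier |  |
| Saturday's | 1 M | 1 M | run made earlier |  |
| flask | 1.0 M | 0.500 M |  | 12 h |

| run | time / h | X / % |
|---|---|---|
| Wednesday's | 1.50 | 20.7 |
| Wednesday's | 3.00 | 24.3 |
| Wednesday's | 5.00 | 22.9 |
| Wednesday's | 6.00 | 23.1 |
| Wednesday's | 8.00 | 22.4 |
| Wednesday's | 10.0 | 22.5 |
| Wednesday's | 12.0 | 22.7 |
| Sunday's | 1.00 | 9.6 |
| Sunday's | 1.33 | 10.0 |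
| Sunday's | 2.00 | 11.0 |
| Sunday's | 3.00 | 10.4 |
| Sunday's | 5.00 | 10.6 |
| Sunday's | 8.00 | 11.8 |
| Sunday's | 12.0 | 10.8 |
| Saturday's | 2.50 | 19.1 |
| Saturday's | 5.00 | 19.4 |
| Saturday's | 8.00 | 19.5 |
| Saturday's | 10.0 | 19.2 |
| Saturday's | 12.0 | 19.5 |

(readings scatter by 0.5 percentage points)

- in percentages every species weighs as the Q in it: one J counts as two
- as a solid, counted per litre of solution: E
- the numbers in the tables scatter by 0.5 percentage points (one standard deviation)
- on the list of suspects stand: Q + G + X -> 2 X; Q + G -> X; 2 Q -> J; E <-> G
- at the start none of E is in solution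
- the reaction counts as stopped when no species that holds the Q changes by six tenths of a point or more over the second half of the time

* at 12 h, what has stopped the reaction, if anything has (for what has run out or reacted, a solid counts together with what of it has only dissolved) (all of Q has reacted / G has run out first / it is still moving)
* amount of X at 12 h, in percent of the Q charged

**Fastest rung.** X climbs first: Sunday's run shows 9.6% of its Q charged at 1.00 h, and Wednesday's run 20.7% at 1.50 h.

**Middle rung.** After the climb each curve can be replaced by its mean. The last 5 readings give 22.7% for Wednesday's run and 10.9% for Sunday's run, each mean carrying an error of about 0.22 percentage points.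

**Slowest rung.** The reading time of 12 h lies far out on these flat stretches, so the flask's answer is expected to be its plateau.

**Charge slope.** Both runs hold E at 0.50 M and differ in Q. The charge slope, the logarithm of the ratio of the two plateau yields divided by the logarithm of the ratio of the charges, is 0.528. At 1.0 M of Q it gives 15.8%. That much X, at one G each, takes 31.5% of the E charge, less than the charge itself, so G is expected to stay in excess and Q to be the limiting reagent, its remainder pairing into J. Saturday's 19.5%, with twice the E of the flask, stands higher than this estimate, so the slope is used here for fixed E.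

**The forecast.** The forecast, higher than this reckoning, expects 17% and "all of Q has reacted", “flat well before 12 h”.

**The result.** The flask gives 16.3% of X and "all of Q has reacted": at 12.0 h, 0% of the charged Q is left, while 67% of the charged G stands, solid or dissolved.

    Q + G + X → 2 X (k = 0.970 L² mol⁻² min⁻¹)
    Q + G → X (k = 0.00210 L mol⁻¹ min⁻¹)
    2 Q → J (k = 0.0850 L mol⁻¹ min⁻¹)
    E ⇌ G, rate k4*(cs4 - [G]) while solid is left; crystals form when [G] > cs4 (solubility = 0.860 M, k = 0.0860 min⁻¹)

Carried from this flask to the neighbour with 1.7 M of Q and the same E, the charge slope gives 12.3%, and that neighbour flask ends at 11.9% of its Q charged.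

The earlier runs and the new flask are simulated from invented constants; noise was put on by code.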